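The epoxycyclohexene ring (7-oxabicyclo[4.1.0]hept-3-ene: oxirane carbons C1/C6, carbinols C2/C5 cis to each other and anti to the oxirane, C3=C4 between them) is read as the singlet-oxygen adduct of a benzene oxide, the valence tautomer of an oxepin. A 2,5-disubstituted oxepin that already carries the side-chain carbinol and a (Z)-vinyl iodide contracts by 6π electrocyclisation; trapping with singlet oxygen and O–O reduction deliver the six-membered ring with all four stereocentres in one operation. The terpenoid half, from a titanocene-mediated radical cyclisation of (R)-epoxygeranyl acetate, is attached by Suzuki coupling, and desilylation ends the route.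

Key step: step 10

Remark on numbering: ring atoms are numbered as in 7-oxabicyclo[4.1.0]hept-3-ene (C1 quaternary oxirane carbon, C6 oxirane CH); C1′ is the side-chain carbinol carbon; TBS = tert-butyldimethylsilyl.

Remark on the chemistry: benzene oxide enantiomers interconvert through the oxepin, so ring chirality cannot be carried through step 9. C1′, set by reagent control in step 4, makes the two anti adducts of step 10 diastereomers, and the wanted one is separated and taken on; at best half of the adduct is therefore used.

Step 1
Reactants: 1 tert-butyldimethyl(prop-2-yn-1-yloxy)silane; 2 ethylene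
Product: 3 2-(TBS-oxymethyl)buta-1,3-diene
Conditions: second-generation Grubbs catalyst (5 mol%), ethylene (1 atm), toluene, 80 °C
Reagents that add atoms: none
Why: Enyne cross-metathesis of a terminal alkyne with ethylene is a known route to 2-substituted 1,3-butadienes and tolerates propargylic silyl ethers.

Step 2
Reactants: 3 2-(TBS-oxymethyl)buta-1,3-diene; 4 methyl propiolate
Product: 5 methyl 4-(TBS-oxymethyl)cyclohexa-1,4-diene-1-carboxylate
Conditions: Me2AlCl (0.2 equiv), CH2Cl2, −20 °C to rt
Reagents that add atoms: none
Why: Lewis acid-promoted Diels–Alder reaction of a 2-substituted diene with a propiolate should follow the para rule (largest diene HOMO coefficient at C1, largest LUMO coefficient at the propiolate β-carbon) and give the 1,4-disubstituted cyclohexa-1,4-diene.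

Step 3
Reactants: 5 methyl 4-(TBS-oxymethyl)cyclohexa-1,4-diene-1-carboxylate; 6 1-propynyllithium
Product: 7 cyclohexadienyl propynyl ketone
Conditions: BF3·OEt2, THF, −78 °C
Reagents that add atoms: none
Why: Acylation of the lithium acetylide by the ester in the presence of BF3·OEt2 should stop at the ynone because the tetrahedral adduct is held as a borate until work-up.

Step 4
Reactants: 7 cyclohexadienyl propynyl ketone
Product: 8 (R)-propargylic alcohol
Conditions: (R)-2-methyl-CBS-oxazaborolidine (0.5 equiv), catecholborane, toluene, −78 °C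
Reagents that add atoms: none
Why: Corey–Bakshi–Shibata reduction, in which the slim propynyl group acts as the small and the α-branched cyclohexadienyl group as the large substituent, so that the (R)-catalyst should deliver hydride to the face giving the (R)-carbinol, the future C1′ centre.

Step 5
Reactants: 8 (R)-propargylic alcohol
Product: 9 (S,Z)-3-iodoallylic alcohol
Conditions: NaAlH2(OCH2CH2OMe)2, THF, 0 °C to rt; EtOAc; then iodine, −78 °C
Reagents that add atoms: iodine, [I][I]
Why: Hydroxyl-directed trans-hydroalumination places aluminium on the distal alkyne carbon in a five-membered aluminate, and iodinolysis with retention gives the (Z)-3-iodoallylic alcohol with iodine cis to C1′ (the descriptor at C1′ changes to S only through the priority rules).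

Step 6
Reactants: 9 (S,Z)-3-iodoallylic alcohol
Product: 10 erythro epoxy alcohol
Conditions: Ti(OiPr)4, L-(+)-diisopropyl tartrate, tBuOOH, 4 Å molecular sieves, CH2Cl2, −20 °C
Reagents that add atoms: tert-butyl hydroperoxide, CC(C)(C)OO
Why: Sharpless asymmetric epoxidation acts only on the ring alkene allylic to the free hydroxyl (the iodoalkene is (Z)-substituted and electron-poor, the other ring alkene has no free hydroxyl), and with L-(+)-tartrate the (S)-carbinol is the fast-reacting matched enantiomer, so the erythro epoxy alcohol should form while residual (R)-carbinol from step 4 stays behind.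

Step 7
Reactants: 10 erythro epoxy alcohol
Product: 11 bis-silyl epoxide
Conditions: TBSOTf, 2,6-lutidine, CH2Cl2, −78 °C
Reagents that add atoms: tert-butyldimethylsilyl triflate, CC(C)(C)[Si](C)(C)OS(=O)(=O)C(F)(F)F
Why: Silylation with the silyl triflate and a hindered base is fast for the hindered secondary alcohol and prevents bromo-etherification in step 8 and epoxide migration in step 9.

Step 8
Reactants: 11 bis-silyl epoxide
Product: 12 trans-dibromide
Conditions: Br2 (1.0 equiv), CH2Cl2, −78 °C
Reagents that add atoms: bromine, BrBr
Why: Anti addition of bromine through the bromonium ion should occur at the electron-rich trisubstituted ring alkene in preference to the deactivated iodoalkene, and either trans-dibromide serves because both new centres are destroyed in step 9.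

Step 9
Reactants: 12 trans-dibromide
Product: 13 2,5-disubstituted oxepin
Conditions: DBU (4 equiv), THF, 0 °C to rt, base-washed glassware, dark; used at once
Reagents that add atoms: none
Why: Twofold E2 dehydrobromination of a 4,5-dibromo-1,2-epoxycyclohexane is the classical (Vogel) entry to benzene oxides, and the 1,4-dialkyl benzene oxide formed equilibrates by valence tautomerism with the 2,5-disubstituted oxepin, which erases the oxirane configuration.

Step 10
Reactants: 13 2,5-disubstituted oxepin
Product: 16 epoxy-ene-diol vinyl iodide (fragment A), via arene oxide 14 (not isolated), via anti endoperoxide 15 (not isolated)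
Conditions: O2, visible light (sodium lamp), tetraphenylporphyrin (cat.), CH2Cl2, −30 °C; then thiourea, MeOH, −30 °C to rt; chromatographic separation from the ring diastereomer
Reagents that add atoms: dioxygen, O=O
Why: Oxepin 13 is in rapid thermal equilibrium with its valence tautomer 14 through a disrotatory 6π electrocyclisation that forms the C1–C6 bond (oxepin C2–C7) and thereby closes the six-membered carbocycle and the oxirane at once, contracting the seven-membered ring; singlet oxygen then adds across the diene termini C2/C5 in a suprafacial [4+2] cycloaddition that closes the 2,3-dioxabicyclo[2.2.2]octene bridge, and thiourea cleaves only the O–O bond. The closest known reaction type is the photooxygenation of benzene oxide–oxepin and of 1-(acyloxymethyl)benzene oxides to anti epoxy endoperoxides, followed by thiourea reduction to cis-enediols. The cis fusion at C1/C6 follows from the disrotatory closure, the anti relation of both new C–O bonds to the oxirane from approach of the oxygen to the face opposite the epoxide oxygen, and their mutual cis relation from the concerted addition and O–O cleavage with retention. The absolute sense at C1/C6 is not fixed by the closure, because both arene oxide enantiomers interconvert through the oxepin; the pre-set C1′ centre turns their adducts into diastereomers, no strong facial bias is counted on, and the wanted (1R,2S,5R,6S) diol 16 is separated from its ring diastereomer. Chemoselectivity for the [4+2] addition is expected because the s-cis cyclohexadiene is far more reactive towards singlet oxygen than the electron-poor iodoalkene and no other oxidisable alkene is yet present, while low temperature and acid-free glassware suppress aromatisation of 14 to a phenol.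

Step 11
Reactants: 17 geranyl acetate
Product: 18 (R)-6,7-epoxygeranyl acetate
Conditions: D-fructose-derived Shi ketone (0.3 equiv), KHSO5 (as 2KHSO5·KHSO4·K2SO4), K2CO3, Bu4NHSO4, MeCN/dimethoxymethane/aqueous buffer pH 10.5, 0 °C
Reagents that add atoms: potassium peroxymonosulfate, [K+].[O-]S(=O)(=O)OO
Why: Shi epoxidation, in which the dioxirane from the D-fructose-derived ketone attacks the electron-rich distal trisubstituted alkene (the 2,3-alkene is deactivated by the allylic acetate) through the spiro transition state that should give the (R)-epoxide.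

Step 12
Reactants: 18 (R)-6,7-epoxygeranyl acetate
Product: 19 hydroxy-γ-cyclogeranyl acetate
Conditions: Cp2TiCl2 (2.2 equiv), Mn dust, THF, rt; dilute aqueous HCl work-up
Reagents that add atoms: none
Why: Cp2TiCl (trivalent titanium) opens the epoxide homolytically to the tertiary radical, which cyclises 6-endo through a chair onto the (E)-alkene; trapping of the new tertiary radical by a second Cp2TiCl and β-hydride elimination give the exocyclic alkene, with the untouched C–O centre and the equatorial CH2OAc group cis, as known for epoxygeranyl acetate (Nugent–RajanBabu epoxide opening).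

Step 13
Reactants: 19 hydroxy-γ-cyclogeranyl acetate
Product: 20 silyl ether acetate
Conditions: TBSOTf, 2,6-lutidine, CH2Cl2, −78 °C to 0 °C
Reagents that add atoms: tert-butyldimethylsilyl triflate, CC(C)(C)[Si](C)(C)OS(=O)(=O)C(F)(F)F
Why: Silyl triflate silylation of the hindered neopentyl-type secondary alcohol is reliable and is needed so that the later aldehyde cannot close to a bridged lactol.

Step 14
Reactants: 20 silyl ether acetate
Product: 21 primary alcohol
Conditions: K2CO3, MeOH, rt
Reagents that add atoms: none
Why: Mild base-catalysed methanolysis removes the acetate without touching the silyl ether or the exocyclic alkene.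

Step 15
Reactants: 21 primary alcohol
Product: 22 γ-cyclocitral-type aldehyde
Conditions: Dess–Martin periodinane, NaHCO3, CH2Cl2, 0 °C; used at once
Reagents that add atoms: none
Why: Dess–Martin oxidation under buffered, non-basic conditions should give the aldehyde without epimerising the α-centre or moving the exocyclic double bond into conjugation.

Step 16
Reactants: 22 γ-cyclocitral-type aldehyde; 23 2-(dichloromethyl)-4,4,5,5-tetramethyl-1,3,2-dioxaborolane
Product: 24 (E)-alkenylboronate (fragment B)
Conditions: CrCl2, LiI, THF, rt
Reagents that add atoms: none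
Why: Takai–Utimoto boryl olefination, in which the geminal dichromium species from the dihalomethylboronate adds to the aldehyde and eliminates to the (E)-alkenylboronate under neutral conditions that preserve the α-centre.

Step 17
Reactants: 16 epoxy-ene-diol vinyl iodide (fragment A); 24 (E)-alkenylboronate (fragment B)
Product: 25 tris-silyl ether of the target
Conditions: PdCl2(dppf) (5 mol%), AsPh3, Cs2CO3, DMF/THF/H2O, rt, dark
Reagents that add atoms: none
Why: Suzuki–Miyaura coupling of the (Z)-alkenyl iodide with the (E)-alkenylboronate proceeds with retention at both partners to the (2Z,4E)-diene, and the carbonate base at room temperature should leave the oxirane, the free diol and the silyl ethers alone.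

Step 18
Reactants: 25 tris-silyl ether of the target
Product: 26 target CNP0357844.1
Conditions: Bu4NF, AcOH (1:1), THF, 0 °C to rt
Reagents that add atoms: none
Why: Fluoride-mediated cleavage of the three silyl ethers, buffered with acetic acid so that no free alkoxide can open or shift the oxirane, should release the target without touching any stereocentre.

Compound list

1 | tert-butyldimethyl(prop-2-yn-1-yloxy)silane | C#CCO[Si](C)(C)C(C)(C)C | starting material
2 | ethylene | C=C | starting material
3 | tert-butyldimethyl[(2-methylidenebut-3-en-1-yl)oxy]silane | C=CC(=C)CO[Si](C)(C)C(C)(C)C | intermediate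
4 | methyl propiolate | C#CC(=O)OC | starting material
5 | methyl 4-({[tert-butyl(dimethyl)silyl]oxy}methyl)cyclohexa-1,4-diene-1-carboxylate | COC(=O)C1=CCC(CO[Si](C)(C)C(C)(C)C)=CC1 | intermediate
6 | 1-propynyllithium | [Li]C#CC | starting material
7 | 1-[4-({[tert-butyl(dimethyl)silyl]oxy}methyl)cyclohexa-1,4-dien-1-yl]but-2-yn-1-one | CC#CC(=O)C1=CCC(CO[Si](C)(C)C(C)(C)C)=CC1 | intermediate
8 | (1R)-1-[4-({[tert-butyl(dimethyl)silyl]oxy}methyl)cyclohexa-1,4-dien-1-yl]but-2-yn-1-ol | CC#C[C@H](O)C1=CCC(CO[Si](C)(C)C(C)(C)C)=CC1 | intermediate
9 | (1S,2Z)-1-[4-({[tert-butyl(dimethyl)silyl]oxy}methyl)cyclohexa-1,4-dien-1-yl]-3-iodobut-2-en-1-ol | I/C(C)=C\[C@H](O)C1=CCC(CO[Si](C)(C)C(C)(C)C)=CC1 | intermediate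
10 | (1S,2Z)-1-[(1S,6S)-4-({[tert-butyl(dimethyl)silyl]oxy}methyl)-7-oxabicyclo[4.1.0]hept-3-en-1-yl]-3-iodobut-2-en-1-ol (erythro epoxy alcohol) | I/C(C)=C\[C@H](O)[C@]12O[C@H]1CC(CO[Si](C)(C)C(C)(C)C)=CC2 | intermediate
11 | TBS ether of 10 at C1′ (same configuration; bis-silyl epoxide) | I/C(C)=C\[C@H](O[Si](C)(C)C(C)(C)C)[C@]12O[C@H]1CC(CO[Si](C)(C)C(C)(C)C)=CC2 | intermediate
12 | 3,4-trans-dibromide of 11 (3,4-dibromo-7-oxabicyclo[4.1.0]heptane; either trans adduct, the two bromine-bearing centres left open) | I/C(C)=C\[C@H](O[Si](C)(C)C(C)(C)C)[C@]12O[C@H]1CC(Br)(CO[Si](C)(C)C(C)(C)C)C(Br)C2 | intermediate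
13 | 2-[(1S,2Z)-1-{[tert-butyl(dimethyl)silyl]oxy}-3-iodobut-2-en-1-yl]-5-({[tert-butyl(dimethyl)silyl]oxy}methyl)oxepin | I/C(C)=C\[C@H](O[Si](C)(C)C(C)(C)C)C1=CC=C(CO[Si](C)(C)C(C)(C)C)C=CO1 | intermediate
14 | (1R,6S)-1-[(1S,2Z)-1-{[tert-butyl(dimethyl)silyl]oxy}-3-iodobut-2-en-1-yl]-4-({[tert-butyl(dimethyl)silyl]oxy}methyl)-7-oxabicyclo[4.1.0]hepta-2,4-diene (arene oxide, reactive valence tautomer of 13) | I/C(C)=C\[C@H](O[Si](C)(C)C(C)(C)C)[C@]12O[C@H]1C=C(CO[Si](C)(C)C(C)(C)C)C=C2 | intermediate
15 | anti epoxy endoperoxide of 14 (O–O bridge from C2 to C5 on the face opposite the oxirane) | I/C(C)=C\[C@H](O[Si](C)(C)C(C)(C)C)[C@]12O[C@H]1[C@H](OO3)C(CO[Si](C)(C)C(C)(C)C)=C[C@@H]23 | intermediate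
16 | (1R,2S,5R,6S)-1-[(1S,2Z)-1-{[tert-butyl(dimethyl)silyl]oxy}-3-iodobut-2-en-1-yl]-4-({[tert-butyl(dimethyl)silyl]oxy}methyl)-7-oxabicyclo[4.1.0]hept-3-ene-2,5-diol | I/C(C)=C\[C@H](O[Si](C)(C)C(C)(C)C)[C@]12O[C@H]1[C@H](O)C(CO[Si](C)(C)C(C)(C)C)=C[C@@H]2O | intermediate
17 | geranyl acetate | CC(=O)OC/C=C(\C)CCC=C(C)C | starting material
18 | (2E)-5-[(2R)-3,3-dimethyloxiran-2-yl]-3-methylpent-2-en-1-yl acetate | CC(=O)OC/C=C(\C)CC[C@H]1OC1(C)C | intermediate
19 | [(1S,3R)-3-hydroxy-2,2-dimethyl-6-methylidenecyclohexyl]methyl acetate | C=C1CC[C@@H](O)C(C)(C)[C@H]1COC(C)=O | intermediate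
20 | [(1S,3R)-3-{[tert-butyl(dimethyl)silyl]oxy}-2,2-dimethyl-6-methylidenecyclohexyl]methyl acetate | C=C1CC[C@@H](O[Si](C)(C)C(C)(C)C)C(C)(C)[C@H]1COC(C)=O | intermediate
21 | [(1S,3R)-3-{[tert-butyl(dimethyl)silyl]oxy}-2,2-dimethyl-6-methylidenecyclohexyl]methanol | C=C1CC[C@@H](O[Si](C)(C)C(C)(C)C)C(C)(C)[C@H]1CO | intermediate
22 | (1S,3R)-3-{[tert-butyl(dimethyl)silyl]oxy}-2,2-dimethyl-6-methylidenecyclohexane-1-carbaldehyde | C=C1CC[C@@H](O[Si](C)(C)C(C)(C)C)C(C)(C)[C@H]1C=O | intermediate
23 | 2-(dichloromethyl)-4,4,5,5-tetramethyl-1,3,2-dioxaborolane | ClC(Cl)B1OC(C)(C)C(C)(C)O1 | starting material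
24 | 2-{(E)-2-[(1S,3R)-3-{[tert-butyl(dimethyl)silyl]oxy}-2,2-dimethyl-6-methylidenecyclohexyl]ethenyl}-4,4,5,5-tetramethyl-1,3,2-dioxaborolane | C=C1CC[C@@H](O[Si](C)(C)C(C)(C)C)C(C)(C)[C@H]1/C=C/B1OC(C)(C)C(C)(C)O1 | intermediate
25 | tris-TBS ether of the target (silyl groups on the cyclohexanol oxygen, on the C1′ oxygen and on the primary oxygen; ring diol free) | C=C1CC[C@@H](O[Si](C)(C)C(C)(C)C)C(C)(C)[C@H]1/C=C/C(C)=C\[C@H](O[Si](C)(C)C(C)(C)C)[C@]12O[C@H]1[C@H](O)C(CO[Si](C)(C)C(C)(C)C)=C[C@@H]2O | intermediate
26 | (1R,2S,5R,6S)-4-(hydroxymethyl)-1-{(1S,2Z,4E)-1-hydroxy-5-[(1S,3R)-3-hydroxy-2,2-dimethyl-6-methylidenecyclohexyl]-3-methylpenta-2,4-dien-1-yl}-7-oxabicyclo[4.1.0]hept-3-ene-2,5-diol | C=C1CC[C@@H](O)C(C)(C)[C@H]1/C=C/C(C)=C\[C@H](O)[C@]12O[C@H]1[C@H](O)C(CO)=C[C@@H]2O | target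

Total step count: 18. Longest linear sequence: 12 steps (steps 1 to 10, then 17 and 18); fragment B takes steps 11 to 16.

Steps most likely to fail

Step 10. The two interconverting arene oxide enantiomers may be trapped at similar rates, so that the wanted diol is at most about half of the adduct and may co-elute with its ring diastereomer. The fallback sets out from 16 as it comes from step 10 (in mixture with its ring diastereomer) and comes back at 16. The mixture is submitted to lipase-catalysed acylation (Burkholderia cepacia lipase, vinyl acetate, tert-butyl methyl ether), which reads the configuration of the ring carbinol C5 and should acylate one diastereomer only; alcohol and ester are then easily separated. If the wanted series is the acylated one, the 5-O-acetate of 16 F4 is returned to 16 with K2CO3 in MeOH.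

Step 2. The Diels–Alder reaction may give a sizeable share of the 1,3-disubstituted (meta) regioisomer that cannot be removed. The fallback sets out from 3 and comes back at 7. A cobalt-catalysed neutral Diels–Alder reaction (CoBr2(dppe), ZnI2, Zn, CH2Cl2, rt) of 3 with the unactivated alkyne 3,3-diethoxyprop-1-yne, para-selective through the cobaltacycle, gives the diene acetal F1. Hydrolysis with oxalic acid on wet silica gives the dienal F2, addition of 1-propynylmagnesium bromide (THF, −78 °C) gives the racemic propargylic alcohol F3, and MnO2 in CH2Cl2 oxidises it to ynone 7.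

Step 18. Slow cleavage of the two hindered secondary silyl ethers may force long fluoride exposure, during which the C5 alkoxide can shift the oxirane or the dienyl carbinol can ionise. The fallback sets out from 16 and 24 and comes back at 26. Both fragments are desilylated separately with HF·pyridine buffered with pyridine in THF (no alkoxide is formed, and neither fragment yet holds the diene), giving the tetraol vinyl iodide F5 and the hydroxy alkenylboronate F6. Suzuki coupling of the two unprotected fragments (PdCl2(dppf), aqueous K3PO4, THF, rt) then gives 26 directly.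

Further compounds

F1 | step 2 | tert-butyl{[4-(diethoxymethyl)cyclohexa-1,4-dien-1-yl]methoxy}dimethylsilane | CCOC(OCC)C1=CCC(CO[Si](C)(C)C(C)(C)C)=CC1
F2 | step 2 | 4-({[tert-butyl(dimethyl)silyl]oxy}methyl)cyclohexa-1,4-diene-1-carbaldehyde | O=CC1=CCC(CO[Si](C)(C)C(C)(C)C)=CC1
F3 | step 2 | racemic 1-[4-({[tert-butyl(dimethyl)silyl]oxy}methyl)cyclohexa-1,4-dien-1-yl]but-2-yn-1-ol | CC#CC(O)C1=CCC(CO[Si](C)(C)C(C)(C)C)=CC1
F4 | step 10 | 5-O-acetate of 16 | I/C(C)=C\[C@H](O[Si](C)(C)C(C)(C)C)[C@]12O[C@H]1[C@H](OC(C)=O)C(CO[Si](C)(C)C(C)(C)C)=C[C@@H]2O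
F5 | step 18 | (1S,2S,5R,6S)-1-[(1S,2Z)-1-hydroxy-3-iodobut-2-en-1-yl]-4-(hydroxymethyl)-7-oxabicyclo[4.1.0]hept-3-ene-2,5-diol | I/C(C)=C\[C@H](O)[C@]12O[C@H]1[C@H](O)C(CO)=C[C@@H]2O
F6 | step 18 | (1R,3S)-2,2-dimethyl-4-methylidene-3-[(E)-2-(4,4,5,5-tetramethyl-1,3,2-dioxaborolan-2-yl)ethenyl]cyclohexan-1-ol | C=C1CC[C@@H](O)C(C)(C)[C@H]1/C=C/B1OC(C)(C)C(C)(C)O1
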